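# Proposed total synthesis of CNP0224912.1 (compound 33) by crotylsilane conjugate cyclization onto an alkylidene lactone

**Conventions.** The lactone–cyclopentane part is numbered as 2-oxabicyclo[3.3.0]octane: C1 (O-bearing fusion carbon), O2, C3 (carbonyl), C4, C5 (second fusion carbon), C6, C7 (spiro carbon), C8. The six-membered ring is C7, C1′ (bears the CH2O or carbonyl carbon), C2′, C3′, C4′, C5′ (bears CH3). "Convex" is the cyclopentane face carrying the two fusion hydrogens; "concave" (endo) is the face carrying O2 and C4.

**Remark on the chemistry (assumption):** 1, 10 and 30 are taken as purchasable in enantiomerically and geometrically pure form.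

## Analysis of the target

Compound 33 is a spiro[4.5] sesquiterpenoid in which a cyclopentane (C1, C5, C6, C7, C8) is cis-fused at C1/C5 to an α-methylene γ-lactone and joined through the quaternary C7 to a cyclohexene (C7, C1′–C5′). The cyclohexene carries the angeloyloxymethyl group on C1′, the C1′=C2′ double bond, a trans-diol at C3′/C4′ and a methyl group at C5′. There are six stereocentres (C1, C5, C7, C3′, C4′, C5′): C5′ is bonded to C7 on the convex face of the bicyclic lactone and C1′ on the concave face, and on the six-membered ring the C5′ methyl is cis to the C3′ hydroxyl, trans to the C4′ hydroxyl and cis to C6. The sensitive groups are the α-methylene lactone (a conjugate acceptor that tolerates neither hydride nor amide bases), the angelate (Z to E isomerisation to the tiglate under base or nucleophilic acyl catalysis) and the allylic secondary alcohol. The synthesis is hard because the quaternary C7 sits next to the tertiary C5′, because configuration must be relayed from the lactone to a ring that stands orthogonal to it, and because two carbonyl carbons (C3 and the carbon on C1′) must change oxidation level independently. The strategy rests on the C7–C5′ bond: in a cyclohexene precursor C5′ is allylic to a C3′=C4′ double bond and C7 is β to a carbonyl on C1′, which is the retron of a crotylsilane adding in conjugate fashion to an exocyclic alkylidene on C7 of the preformed cis-fused lactone. Because C7 and C5′ are both trigonal in that precursor, their relative configuration is set by the geometries of the two alkenes, so the alkylidene geometry has to be defined and not left open.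

## Retrosynthetic reasoning

**33 to 32, 29 and 30.** The last bonds cut are the two O–Si bonds and the ester C–O bond between the CH2O on C1′ and the angeloyl carbon. They go last because the angelate survives neither strong base nor hydride. The forward steps must acylate the primary allylic alcohol of 29 with 30 without Z to E isomerisation, then remove the silyl groups under weakly acidic conditions.

**29 to 26 (through 27 and 28).** The exocyclic carbon on C4 is cut. It is installed by aminomethylation of the lactone enolate and elimination, at a point where C4 is the only enolisable carbon (C1′ is sp2) and before the base-sensitive angelate exists. The forward step must alkylate a lactone enolate in the presence of an alkoxide.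

**26 to 25, 24, 23 and 22.** The C3′–O and C4′–O bonds are cut. The trans-diol is traced to the vinyl epoxide 23 opened at the allylic C3′, and 23 to the dienal 22. The aldehyde on C1′ does three jobs: it deactivates C1′=C2′ toward the peracid, it makes C3′ the site of epoxide opening, and it can later be reduced by a hydride that does not touch the lactone. The forward steps need epoxidation of C3′=C4′ on the face opposite the C5′ methyl and opening with inversion at C3′.

**22 to 21, 20 and 19.** The C1′=C2′ unsaturation and the oxidation level of the carbon on C1′ are adjusted here. In the ester 19 the lactone CH2 is more acidic and the lactone carbonyl more electrophilic than the ester, so neither selective enolisation nor selective reduction of the ester is available. Both carbonyls are therefore reduced (20) and re-oxidised to different levels (21), after which the aldehyde α-CH can be dehydrogenated selectively. The price is one redox loop; the gain is clean differentiation of the two carbonyl carbons for the rest of the route.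

**19 to 18 (key disconnection).** The C7–C5′ bond is cut, opening the six-membered ring. This removes the quaternary and the adjacent tertiary stereocentre in one stroke and leaves a precursor whose stereochemical information lies in one C–Si centre and two double bonds. The forward reaction must attack C7 from the convex face, close through a half-chair, and proceed anti to silicon. All three demands agree only for the (2Z) alkylidene combined with the (4R) silane, so the precursor is the single geometric isomer 18.

**18 to 17.** No skeletal bond is cut here; only the alkylidene geometry is sorted. C6 and C8 differ only at a distance, so no olefination can be expected to favour one geometry, and the alkylidene ester is first obtained as the geometric mixture 17. The (2Z) isomer 18 is taken out by chromatography, and the remainder is re-equilibrated photochemically and separated again, so that both geometries of 17 are funnelled into 18.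

**17 to 15, 9 and 13.** The C7=C1′ double bond is cut by aldol–dehydration, which joins the two fragments. The addition must avoid base because 13 is a β-acyloxy ketone. The elimination must go toward the ester α-carbon and not into the ring.

**13 to 12 and 10.** The C7–O bond is cut: hydration of the C6=C7 alkene with oxygen at C7, then oxidation. C1 and C5 are bought with 10.

**9 to 7, 5, 3, 1 and 2.** The chain is shortened by one carbon (Arndt–Eistert retron). The bond between C3 and the α-carbon of 5 is cut as a [3,3] retron that transfers the carbinol configuration of 3 to the C–Si centre and sets the E alkene. The C–Si bond is cut as a hydrosilylation of 1 with 2.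

## Alternatives that were turned down

**Alternative 1: ring-closing enyne metathesis to the 1-vinylcyclohexene A1.**
- Disconnection: the C1′=C2′ double bond, traced to an alkyne on the quaternary carbon and the terminal alkene of a chain that already carries C3′, C4′ and C5′ as sp3 stereocentres.
- Forward key step: a ruthenium alkylidene engages the alkene, then the alkyne, closing the cyclohexene and leaving a vinyl group on C1′.
- For: the contiguous triad and the quaternary carbon are fixed by acyclic methods before ring closure, so the diol configuration does not depend on a late substrate-controlled oxidation. On this point it is stronger than the chosen route. The hindered ring alkene also forms without elimination chemistry.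
- Against: the quaternary carbon with two differentiated arms next to the methyl-bearing carbon must be built acyclically, which moves the hardest stereochemical problem instead of solving it. An alkyne on a fully substituted carbon is a slow metathesis partner. After A1 the cyclopentane, the cis lactone and its methylene must still be built from the two arms, the vinyl group must lose a carbon, and four protecting groups must be handled.
- Comparison: the chosen route forms C7, C5′ and the ring in one step on a purchased cis lactone and excises no carbon; in exchange it accepts a late epoxidation and opening for the diol.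

**Alternative 2: acid-induced ring contraction of alantolactone A2 to the spiro lactone A3.**
- Disconnection: the bond between the spiro carbon and C8, traced to a 1,2-shift in a 6/6/5 skeleton.
- Forward key step: protonation of the trisubstituted ring alkene gives a tertiary cation at the future spiro carbon, the CH2 next to the lactone carbinol migrates to it from the angular-methyl carbon, and proton loss leaves the vinyl methyl.
- For: one step from a commercial terpenoid that already has the cis lactone, its methylene and the secondary methyl. In step count to the carbon skeleton it cannot be matched by the chosen route.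
- Against: the cation has other exits (hydride and methyl shifts, plain alkene migration) and the methylene lactone itself isomerises in acid. The spiro configuration is dictated by the migration and cannot be chosen. A3 lacks all three oxygens of the six-membered ring: the vinyl methyl can be oxidised allylically, but a trans-diol on two unactivated ring CH2 groups calls for several poorly selective C–H functionalisations next to a methylene lactone.
- Comparison: the chosen route is longer to the skeleton, but its key step leaves an alkene exactly where the diol is needed and a carbonyl on C1′ where the CH2O is needed.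

**Alternative 3: allenic hetero-Pauson–Khand reaction to A4, the bis(tert-butyldimethylsilyl) ether of 33.**
- Disconnection: three bonds at once, namely C1–C5, C3–C4 and C3–O2.
- Forward key step: a metal carbonyl promoter couples an aldehyde C=O, the internal double bond of an allene and one carbonyl ligand, closing cyclopentane and methylene lactone in one operation.
- For: the most convergent endgame. The methylene lactone arises without enolate chemistry and after the angelate is in place, so the ordering constraints of the chosen endgame disappear. On this point it is stronger.
- Against: the hetero variant with an aldehyde and an allene has little support for 5,5-systems. The two new stereocentres C1 and C5 would have to be induced by the quaternary C7, whose two arms are nearly alike, which is the same remote-control problem in its worst form. Regiochemistry between the two allene double bonds, and heat with stoichiometric metal in the presence of an allylic angelate, add risk. The cyclisation substrate with its quaternary carbon must still be made stereoselectively.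
- Comparison: the chosen route buys C1 and C5 and uses them to set C7. It is less convergent, but every stereocentre has an identifiable control element.

Key step: step 10

## Route

**Step 1**
Reactants: 1 (R)-but-3-yn-2-ol; 2 dimethylphenylsilane
Product: 3 (2R,3E)-4-(dimethylphenylsilyl)but-3-en-2-ol
Conditions: Pt2[(CH2=CHSiMe2)2O]3 (0.1 mol %), P(t-Bu)3, THF, 0 °C → rt
Reagents that add atoms: none
Why: Hydrosilylation of a terminal propargylic alcohol with a zerovalent platinum–trialkylphosphine catalyst is a syn addition that places silicon on the terminal carbon and gives the (E)-vinylsilane; the carbinol centre is not touched.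

**Step 2**
Reactants: 3 (2R,3E)-4-(dimethylphenylsilyl)but-3-en-2-ol
Product: 5 (3R,4E)-3-(dimethylphenylsilyl)hex-4-enoic acid, via methyl ester 4 (not isolated)
Conditions: MeC(OMe)3, EtCO2H (cat.), toluene, reflux (MeOH distilled off); then LiOH, THF/MeOH/H2O, rt; 1 M HCl to pH 3, 0 °C
Reagents that add atoms: trimethyl orthoacetate, CC(OC)(OC)OC; lithium hydroxide, [Li+].[OH-]
Why: Johnson–Claisen rearrangement through a chair transition state with the carbinol methyl equatorial transfers the (R) carbinol configuration to the new (R) C–Si centre and gives the E alkene; saponification of the crude ester leaves the allylsilane alone.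

**Step 3**
Reactants: 5 (3R,4E)-3-(dimethylphenylsilyl)hex-4-enoic acid
Product: 7 (4R,5E)-1-diazo-4-(dimethylphenylsilyl)hept-5-en-2-one, via mixed anhydride 6 (not isolated)
Conditions: i-BuOCOCl, Et3N, THF, −15 °C; then CH2N2, Et2O, 0 °C
Reagents that add atoms: diazomethane, C=[N+]=[N-]
Why: First half of an Arndt–Eistert homologation; activation as the mixed carbonic anhydride avoids the hydrogen chloride of acid chloride formation, which could protodesilylate the allylsilane.

**Step 4**
Reactants: 7 (4R,5E)-1-diazo-4-(dimethylphenylsilyl)hept-5-en-2-one
Product: 9 methyl (4R,5E)-4-(dimethylphenylsilyl)hept-5-enoate, via ketene 8 (not isolated)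
Conditions: AgOCOPh (0.1 equiv), Et3N, MeOH/THF, rt, dark
Reagents that add atoms: methanol, CO
Why: Silver-catalysed Wolff rearrangement; the migrating CH2 carries the untouched C–Si stereocentre one carbon further from the carboxyl, and methanol traps the ketene.

**Step 5**
Reactants: 10 (1R,5S)-2-oxabicyclo[3.3.0]oct-6-en-3-one
Product: 12 (1R,5R,7R)-7-hydroxy-2-oxabicyclo[3.3.0]octan-3-one (hydroxyl endo), via organomercurial 11 (not isolated)
Conditions: Hg(OAc)2, THF/H2O, rt; then NaBH4, 3 M NaOH, 0 °C; then 2 M HCl (pH 2), rt
Reagents that add atoms: water, O
Why: Oxymercuration–demercuration; the mercurinium ion should form on the convex face and be opened by water from the concave face at C7, because C6 is shielded there by the adjacent C4 methylene, the same sense as in Prins additions to this alkene. Acidification re-closes any lactone opened by hydroxide, and the C7 configuration is erased in step 6.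

**Step 6**
Reactants: 12 (1R,5R,7R)-7-hydroxy-2-oxabicyclo[3.3.0]octan-3-one
Product: 13 (1R,5R)-2-oxabicyclo[3.3.0]octane-3,7-dione
Conditions: DMP (1,1,1-triacetoxy-1,1-dihydro-1,2-benziodoxol-3(1H)-one), CH2Cl2, rt
Reagents that add atoms: none
Why: Oxidation of a secondary alcohol under non-basic conditions; base is avoided because 13 is a β-acyloxy ketone that would expel the lactone carboxylate by E1cB elimination.

**Step 7**
Reactants: 9 methyl (4R,5E)-4-(dimethylphenylsilyl)hept-5-enoate; 13 (1R,5R)-2-oxabicyclo[3.3.0]octane-3,7-dione
Product: 15 methyl (4R,5E)-4-(dimethylphenylsilyl)-2-[(1R,5R)-7-endo-hydroxy-3-oxo-2-oxabicyclo[3.3.0]oct-7-yl]hept-5-enoate (C2 epimers), via ketene silyl acetal 14 (not isolated)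
Conditions: 9, LiN(i-Pr)2, THF, −78 °C; Me3SiCl, −78 °C → rt; solvent exchange to CH2Cl2; then 13, TiCl4, −78 °C; aq. NaHCO3
Reagents that add atoms: none
Why: Mukaiyama aldol addition to a ketone; Lewis-acid conditions avoid enolising the β-acyloxy ketone, and the ketene silyl acetal is far more nucleophilic than the crotylsilane in the same molecule. Attack is expected from the convex face, and both new stereocentres disappear in step 8.

**Step 8**
Reactants: 15 methyl (4R,5E)-4-(dimethylphenylsilyl)-2-[(1R,5R)-7-endo-hydroxy-3-oxo-2-oxabicyclo[3.3.0]oct-7-yl]hept-5-enoate
Product: 17 methyl (4R,5E)-4-(dimethylphenylsilyl)-2-[(1R,5R)-3-oxo-2-oxabicyclo[3.3.0]oct-7-ylidene]hept-5-enoate (2E/2Z mixture of alkylidene isomers), via methanesulfonate 16 (not isolated)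
Conditions: MeSO2Cl, Et3N, CH2Cl2, −20 °C; then DBU, −20 → 0 °C
Reagents that add atoms: none
Why: Sulfonylation of the tertiary alcohol and E1cB elimination through the ester enolate should place the alkene in conjugation (exocyclic) and not in the ring. No bias between the alkylidene geometries is expected because C6 and C8 differ only remotely, so both should form in comparable amounts and 17 is carried on as this mixture. Base contact is kept short because deprotonation at C8 would expel the lactone oxygen from C1.

**Step 9**
Reactants: 17 methyl (4R,5E)-4-(dimethylphenylsilyl)-2-[(1R,5R)-3-oxo-2-oxabicyclo[3.3.0]oct-7-ylidene]hept-5-enoate (2E/2Z mixture of alkylidene isomers)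
Product: 18 methyl (2Z,4R,5E)-4-(dimethylphenylsilyl)-2-[(1R,5R)-3-oxo-2-oxabicyclo[3.3.0]oct-7-ylidene]hept-5-enoate (CO2CH3 cis to C8)
Conditions: SiO2 chromatography (2Z isomer collected); 2E-rich remainder: hν (λ > 300 nm), acetophenone (sens.), C6H6, rt, then SiO2 chromatography; cycle repeated
Reagents that add atoms: none
Why: The two geometries of 17 place the ester either beside C8 (next to the lactone oxygen) or beside C6 and should be separable on silica. Triplet-sensitised E/Z isomerisation of an α,β-unsaturated ester should return the (2E)-rich remainder to a near-photostationary mixture, so repeated separation funnels the material into 18. The enoate is the lowest-lying triplet acceptor in the molecule, so the isolated (E)-crotyl double bond and the C–Si centre should keep their configuration.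

**Step 10 (key step)**
Reactants: 18 methyl (2Z,4R,5E)-4-(dimethylphenylsilyl)-2-[(1R,5R)-3-oxo-2-oxabicyclo[3.3.0]oct-7-ylidene]hept-5-enoate
Product: 19 spiro ester (cis-2-oxabicyclo[3.3.0]octan-3-one spiro-joined at C7 to a cyclohex-3′-ene bearing CO2CH3 on C1′ and CH3 on C5′; C5′ on the convex face; CH3 cis to C6; C1′ epimers)
Conditions: TiCl4 (2.5 equiv), 2,6-di-tert-butyl-4-methylpyridine (0.3 equiv), CH2Cl2, −78 → −40 °C; aq. NaHCO3
Reagents that add atoms: none
Why: TiCl4 binds the ester carbonyl (a second equivalent is taken up by the lactone) and makes C7 electrophilic; the crotyl terminus (the future C5′) attacks C7, the β-silyl cation loses silicon to chloride to give the C3′=C4′ alkene, and the titanium enolate is protonated on work-up. The closest known reaction type is the intramolecular Hosomi–Sakurai conjugate allylation, in the topology where the silicon-bearing carbon stays in the ring, as in crotylsilane annulations that give cyclohexenes and dihydropyrans. The ring that closes is six-membered, 6-endo-trig with respect to the acceptor (C7 and C1′ both end up in the ring), through a half-chair in which the C–Si bond is perpendicular to the allyl plane and the C2′ methylene is "inside", which makes the new ring alkene cis. C7 is set by attack on the convex face of the cis-fused bicyclic lactone, so that C5′ ends anti to O2 and C4. The configuration of C5′ relative to C7 is fixed by the two alkene geometries: in the half-chair the C2′ methylene is cis to C6 (Z alkylidene) and the methyl of the (E)-crotyl unit is pseudo-equatorial, which places the methyl cis to C6 as in 33. The same absolute sense is demanded by anti SE2′ attack of the (4R) silane, so convex-face attack, half-chair closure and anti SE2′ are matched only for the (2Z)/(4R) combination, which is why the (2E) component of 17 is removed in step 9. The step needs 1,4- over 1,2-addition, secured by the ester function, and C–C bond formation over protodesilylation, secured by the hindered pyridine base, low temperature and dry conditions. The configuration at C1′ is of no consequence because C1′ becomes sp2 in step 13.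

**Step 11**
Reactants: 19 spiro ester
Product: 20 lactol alcohol (19 with C3 as hemiacetal CHOH and CH2OH on C1′; anomers and C1′ epimers)
Conditions: i-Bu2AlH (4 equiv), CH2Cl2, −78 → −20 °C; aq. KNaC4H4O6
Reagents that add atoms: none
Why: Hydride reduction takes the lactone to the lactol and the hindered ester to the primary alcohol; since the lactone is both the more acidic and the more electrophilic carbonyl, the two are reduced together and re-oxidised to different levels in step 12, where any aldehyde left on C1′ converges.

**Step 12**
Reactants: 20 lactol alcohol
Product: 21 lactone aldehyde (19 with CHO in place of CO2CH3; C1′ epimers)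
Conditions: TEMPO (2,2,6,6-tetramethylpiperidin-1-oxyl, 0.2 equiv), PhI(OAc)2 (2.5 equiv), CH2Cl2, rt
Reagents that add atoms: none
Why: Oxoammonium oxidation takes the lactol to the lactone and the primary alcohol to the aldehyde without going on to the acid; the two carbonyl carbons are now distinct, the aldehyde being far more enolisable and far more reducible than the lactone.

**Step 13**
Reactants: 21 lactone aldehyde
Product: 22 dienal (spiro lactone with C1′(CHO)=C2′ and C3′=C4′ double bonds and the C5′ methyl)
Conditions: IBX (2-iodoxybenzoic acid, 3 equiv), DMSO, 70 °C
Reagents that add atoms: none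
Why: Dehydrogenation of an aldehyde through its enol by pentavalent iodine; only C1′–H can enolise toward the aldehyde (C7 is quaternary), the lactone is inert, and the new C1′=C2′ bond is conjugated with C3′=C4′.

**Step 14**
Reactants: 22 dienal
Product: 23 3′,4′-epoxide of 22 (oxygen trans to the C5′ methyl)
Conditions: mCPBA, NaHCO3, CH2Cl2, 0 °C
Reagents that add atoms: 3-chloroperoxybenzoic acid, OOC(=O)c1cccc(Cl)c1
Why: Peracid epoxidation of a 2,4-dienal should take place at the distal C3′=C4′ bond, because C1′=C2′ is deactivated by the aldehyde; the pseudo-axial C5′ methyl next to C4′ shields one face, so oxygen should enter trans to the methyl.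

**Step 15**
Reactants: 23 epoxide
Product: 24 trans-diol (3′-OH cis and 4′-OH trans to the C5′ methyl; CHO on C1′=C2′)
Conditions: HClO4 (cat.), THF/H2O (3:1), 0 °C → rt
Reagents that add atoms: water, O
Why: Acid-catalysed hydrolysis of a vinyl epoxide; water should attack the allylic C3′ with inversion, since C4′ is not activated and is flanked by C5′, which gives the diol configuration of 33.

**Step 16**
Reactants: 24 trans-diol
Product: 25 3′,4′-bis(triethylsilyl) ether of 24
Conditions: Et3SiCl, imidazole, DMAP (cat.), DMF, 0 °C → rt
Reagents that add atoms: chlorotriethylsilane, CC[Si](Cl)(CC)CC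
Why: Silylation of both secondary alcohols; triethylsilyl ethers withstand hydride, amide base and acylation and come off at the end under weakly acidic fluoride conditions that spare the angelate and the methylene lactone.

**Step 17**
Reactants: 25 bis(triethylsilyl) ether
Product: 26 allylic alcohol (CH2OH on C1′ in place of the CHO of 25)
Conditions: NaBH4, CeCl3·7H2O, MeOH, −40 °C
Reagents that add atoms: none
Why: Luche 1,2-reduction of the enal; the γ-lactone is not reduced by borohydride under these conditions.

**Step 18**
Reactants: 26 allylic alcohol
Product: 27 Mannich base (26 with CH2N(CH3)2 on C4; C4 configuration not defined)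
Conditions: LiN(i-Pr)2 (2.3 equiv), THF, −78 °C; CH2=NMe2+ I− (3 equiv), −78 °C → rt; aq. NH4Cl
Reagents that add atoms: dimethyl(methylidene)ammonium iodide, C=[N+](C)C.[I-]
Why: Mannich aminomethylation of the lactone enolate; C4 is now the only enolisable carbon, the primary hydroxyl is carried as its alkoxide, and any N,O-acetal formed there hydrolyses on work-up.

**Step 19**
Reactants: 27 Mannich base
Product: 29 α-methylene lactone (26 with =CH2 on C4), via ammonium iodide 28 (not isolated)
Conditions: MeI, MeOH, rt; then aq. NaHCO3, EtOAc, rt
Reagents that add atoms: none
Why: Quaternisation of the amine and E1cB loss of trimethylamine give the α-methylene lactone under conditions too mild to touch the silyl ethers or the free alcohol.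

**Step 20**
Reactants: 29 α-methylene lactone; 30 angelic acid
Product: 32 3′,4′-bis(triethylsilyl) ether of 33, via mixed anhydride 31 (not isolated)
Conditions: 30, 2,4,6-Cl3C6H2COCl, Et3N, toluene, rt; then 29, 75 °C
Reagents that add atoms: none
Why: Yamaguchi esterification run without DMAP, because nucleophilic catalysts promote Z to E isomerisation of activated angelates; only the primary allylic hydroxyl is free, and no strong base follows this step.

**Step 21**
Reactants: 32 bis(triethylsilyl) ether of 33
Product: 33 CNP0224912.1
Conditions: HF·pyridine, pyridine, THF, 0 °C → rt
Reagents that add atoms: none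
Why: Buffered fluoride cleavage of the two triethylsilyl ethers; neither the angelate nor the methylene lactone reacts under these weakly acidic conditions.

## Compound list

1 | (R)-but-3-yn-2-ol | C[C@@H](O)C#C | starting material
2 | dimethylphenylsilane | C[SiH](C)c1ccccc1 | starting material
3 | (2R,3E)-4-(dimethylphenylsilyl)but-3-en-2-ol | C[C@@H](O)/C=C/[Si](C)(C)c1ccccc1 | intermediate
4 | methyl (3R,4E)-3-(dimethylphenylsilyl)hex-4-enoate | COC(=O)C[C@H](/C=C/C)[Si](C)(C)c1ccccc1 | intermediate
5 | (3R,4E)-3-(dimethylphenylsilyl)hex-4-enoic acid | OC(=O)C[C@H](/C=C/C)[Si](C)(C)c1ccccc1 | intermediate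
6 | isobutyl carbonic mixed anhydride of 5 | CC(C)COC(=O)OC(=O)C[C@H](/C=C/C)[Si](C)(C)c1ccccc1 | intermediate
7 | (4R,5E)-1-diazo-4-(dimethylphenylsilyl)hept-5-en-2-one | [N-]=[N+]=CC(=O)C[C@H](/C=C/C)[Si](C)(C)c1ccccc1 | intermediate
8 | (4R,5E)-4-(dimethylphenylsilyl)hepta-1,5-dien-1-one (ketene) | O=C=CC[C@H](/C=C/C)[Si](C)(C)c1ccccc1 | intermediate
9 | methyl (4R,5E)-4-(dimethylphenylsilyl)hept-5-enoate | COC(=O)CC[C@H](/C=C/C)[Si](C)(C)c1ccccc1 | intermediate
10 | (1R,5S)-2-oxabicyclo[3.3.0]oct-6-en-3-one | C1C(=O)O[C@@H]2CC=C[C@H]12 | starting material
11 | 6-exo-(acetoxymercurio)-7-endo-hydroxy-2-oxabicyclo[3.3.0]octan-3-one | C1C(=O)O[C@@H]2C[C@H](O)[C@@H]([Hg]OC(C)=O)[C@H]12 | intermediate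
12 | (1R,5R,7R)-7-hydroxy-2-oxabicyclo[3.3.0]octan-3-one (hydroxyl endo) | C1C(=O)O[C@@H]2C[C@H](O)C[C@H]12 | intermediate
13 | (1R,5R)-2-oxabicyclo[3.3.0]octane-3,7-dione | C1C(=O)O[C@@H]2CC(=O)C[C@H]12 | intermediate
14 | methyl trimethylsilyl ketene acetal of 9 | COC(O[Si](C)(C)C)=CC[C@H](/C=C/C)[Si](C)(C)c1ccccc1 | intermediate
15 | methyl (4R,5E)-4-(dimethylphenylsilyl)-2-[(1R,5R)-7-endo-hydroxy-3-oxo-2-oxabicyclo[3.3.0]oct-7-yl]hept-5-enoate (C2 epimers) | C1C(=O)O[C@@H]2C[C@](O)(C[C@H]12)C(C(=O)OC)C[C@H](/C=C/C)[Si](C)(C)c3ccccc3 | intermediate
16 | tertiary methanesulfonate of 15 | C1C(=O)O[C@@H]2C[C@](OS(C)(=O)=O)(C[C@H]12)C(C(=O)OC)C[C@H](/C=C/C)[Si](C)(C)c3ccccc3 | intermediate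
17 | methyl (4R,5E)-4-(dimethylphenylsilyl)-2-[(1R,5R)-3-oxo-2-oxabicyclo[3.3.0]oct-7-ylidene]hept-5-enoate, 2E/2Z mixture of alkylidene isomers | C1C(=O)O[C@@H]2CC(=C(C(=O)OC)C[C@H](/C=C/C)[Si](C)(C)c3ccccc3)C[C@H]12 | intermediate
18 | methyl (2Z,4R,5E)-4-(dimethylphenylsilyl)-2-[(1R,5R)-3-oxo-2-oxabicyclo[3.3.0]oct-7-ylidene]hept-5-enoate (CO2CH3 cis to C8) | C1C(=O)O[C@@H]2C/C(=C(\C(=O)OC)C[C@H](/C=C/C)[Si](C)(C)c3ccccc3)C[C@H]12 | intermediate
19 | spiro ester: cis-2-oxabicyclo[3.3.0]octan-3-one spiro-joined at C7 to a cyclohex-3′-ene with CO2CH3 on C1′ (epimers) and CH3 on C5′; C5′ on the convex face, CH3 cis to C6 | C1C(=O)O[C@@H]2C[C@@]3(C[C@H]12)C(C(=O)OC)CC=C[C@@H]3C | intermediate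
20 | lactol alcohol: 19 with C3 as CHOH (anomers) and CH2OH on C1′ | C1C(O)O[C@@H]2C[C@@]3(C[C@H]12)C(CO)CC=C[C@@H]3C | intermediate
21 | lactone aldehyde: 19 with CHO in place of CO2CH3 | C1C(=O)O[C@@H]2C[C@@]3(C[C@H]12)C(C=O)CC=C[C@@H]3C | intermediate
22 | dienal: spiro lactone with C1′(CHO)=C2′ and C3′=C4′ double bonds | C1C(=O)O[C@@H]2C[C@@]3(C[C@H]12)C(C=O)=CC=C[C@@H]3C | intermediate
23 | 3′,4′-epoxide of 22, oxygen trans to the C5′ methyl | C1C(=O)O[C@@H]2C[C@@]3(C[C@H]12)C(C=O)=C[C@H]4O[C@H]4[C@@H]3C | intermediate
24 | trans-diol enal: 3′-OH cis and 4′-OH trans to the C5′ methyl | C1C(=O)O[C@@H]2C[C@@]3(C[C@H]12)C(C=O)=C[C@H](O)[C@@H](O)[C@@H]3C | intermediate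
25 | 3′,4′-bis(triethylsilyl) ether of 24 | C1C(=O)O[C@@H]2C[C@@]3(C[C@H]12)C(C=O)=C[C@H](O[Si](CC)(CC)CC)[C@@H](O[Si](CC)(CC)CC)[C@@H]3C | intermediate
26 | allylic alcohol: 25 with CH2OH in place of CHO | C1C(=O)O[C@@H]2C[C@@]3(C[C@H]12)C(CO)=C[C@H](O[Si](CC)(CC)CC)[C@@H](O[Si](CC)(CC)CC)[C@@H]3C | intermediate
27 | Mannich base: 26 with CH2N(CH3)2 on C4 | CN(C)CC1C(=O)O[C@@H]2C[C@@]3(C[C@H]12)C(CO)=C[C@H](O[Si](CC)(CC)CC)[C@@H](O[Si](CC)(CC)CC)[C@@H]3C | intermediate
28 | trimethylammonium iodide of 27 | C[N+](C)(C)CC1C(=O)O[C@@H]2C[C@@]3(C[C@H]12)C(CO)=C[C@H](O[Si](CC)(CC)CC)[C@@H](O[Si](CC)(CC)CC)[C@@H]3C.[I-] | intermediate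
29 | α-methylene lactone: 26 with =CH2 on C4 | C=C1C(=O)O[C@@H]2C[C@@]3(C[C@H]12)C(CO)=C[C@H](O[Si](CC)(CC)CC)[C@@H](O[Si](CC)(CC)CC)[C@@H]3C | intermediate
30 | angelic acid, (Z)-2-methylbut-2-enoic acid | C/C=C(/C)C(=O)O | starting material
31 | mixed anhydride of 30 with 2,4,6-trichlorobenzoic acid | C/C=C(/C)C(=O)OC(=O)c1c(Cl)cc(Cl)cc1Cl | intermediate
32 | 3′,4′-bis(triethylsilyl) ether of 33 | C=C1C(=O)O[C@@H]2C[C@@]3(C[C@H]12)C(COC(=O)/C(C)=C\C)=C[C@H](O[Si](CC)(CC)CC)[C@@H](O[Si](CC)(CC)CC)[C@@H]3C | intermediate
33 | CNP0224912.1 | C=C1C(=O)O[C@@H]2C[C@@]3(C[C@H]12)C(COC(=O)/C(C)=C\C)=C[C@H](O)[C@@H](O)[C@@H]3C | target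

## Step count and the least certain steps

Total: 21 steps. Longest linear sequence: 19 steps (steps 1–4 and 7–21); the lactone branch (steps 5 and 6) joins at step 7.

**Step 10 (key step).** The most likely failure is protodesilylation of the crotylsilane outrunning C–C bond formation, because a tetrasubstituted mono-ester acceptor is only modestly activated by a Lewis acid and the new bond creates a quaternary centre. A second risk is attack on the concave face if the convex-face preference at the remote C7 is small. The fallback activates the nucleophile instead of the electrophile: starting from 18, anhydrous tetrabutylammonium difluorotriphenylsilicate in THF (−20 °C → rt) should turn the silane into an allyl anion equivalent that adds to the unactivated enoate through the same six-membered half-chair (a four-membered alternative through the silicon-bearing carbon is not viable), and protonation returns the route at 19. The C7/C5′ relationship is then carried by the two alkene geometries alone. This fallback makes no compound outside the list (F0).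

**Step 8.** The elimination may lose regiocontrol (ring-alkene isomers) and offers no geometric control, so the throughput depends on the separation and photochemical recycling of step 9; prolonged base may also open the lactone through deprotonation at C8. If the two geometries of 17 cannot be separated in step 9, 17 can be taken into step 10 as the mixture, where only the (2Z) isomer has a matched pathway. The fallback avoids the alkylidene altogether: starting from 15, acetylation (Ac2O, DMAP, Et3N, CH2Cl2, 40 °C) should give the tertiary acetate F1, and SnCl4 (CH2Cl2, −78 °C) should ionise it to the tertiary C7 cation, which the crotylsilane captures through the same half-chair. Because C7–C1′ is then a freely rotating single bond, no alkene geometry is involved, and anti SE2′ delivery from the (4R) silane together with convex-face attack decides C5′. The route is rejoined at 19.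

**Step 5.** Water delivery may show poor regioselectivity between C6 and C7, since both alkene carbons are secondary and the bias is only steric. The fallback separates electrophile addition from reduction: starting from 10, N-bromosuccinimide in DMSO/H2O (0 °C) should give the bromohydrin F2 (6-exo-bromo, 7-endo-hydroxy) by SN2-like opening of the convex bromonium ion at the less shielded C7, and Bu3SnH/AIBN (benzene, 80 °C) should remove the bromine. The route is rejoined at 12.

**Step 13.** Enolisation of a neopentyl-type aldehyde is slow, and hot acidic DMSO may cause epimerisation at C5′ through extended enolisation of the product or over-oxidation. The fallback is a Saegusa dehydrosilylation at room temperature: starting from 21, Me3SiCl/NaI/Et3N (MeCN, rt) should silylate only the aldehyde to the trimethylsilyl enol ether F3, and Pd(OAc)2 (1 equiv, divalent palladium, MeCN, rt) should give the enal. The route is rejoined at 22.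

**Step 14.** A single allylic methyl may discriminate the two faces insufficiently, and the peracid may oxidise the aldehyde. The fallback replaces epoxidation and anti opening by syn-dihydroxylation and inversion: starting from 22, OsO4 (cat.) with N-methylmorpholine N-oxide (acetone/H2O) should dihydroxylate the electron-richer C3′=C4′ bond trans to the methyl, the bulkier reagent being more face-selective, to give the cis-diol F4. Mitsunobu reaction (PPh3, diisopropyl azodicarboxylate, 4-nitrobenzoic acid, THF, 0 °C) should invert the more reactive allylic C3′ to give the 4-nitrobenzoate F5, and K2CO3/MeOH (0 °C) should release the diol. The route is rejoined at 24.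

**Step 20.** The angelate may isomerise to the tiglate during acyl transfer, by addition–elimination of amine on the activated acyl group. The fallback reverses the polarity so that the acid is never acyl-activated: starting from 29, CBr4/PPh3 (CH2Cl2, 0 °C) should give the allylic bromide F6, and the caesium salt of 30 (Cs2CO3, DMF, rt) should displace bromide at the primary carbon. The route is rejoined at 32.

## Further compounds

F0 | step 10 | none | none
F1 | step 8 | tertiary acetate of 15 | C1C(=O)O[C@@H]2C[C@](OC(C)=O)(C[C@H]12)C(C(=O)OC)C[C@H](/C=C/C)[Si](C)(C)c3ccccc3
F2 | step 5 | 6-exo-bromo-7-endo-hydroxy-2-oxabicyclo[3.3.0]octan-3-one | C1C(=O)O[C@@H]2C[C@H](O)[C@@H](Br)[C@H]12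
F3 | step 13 | trimethylsilyl enol ether of 21 | C1C(=O)O[C@@H]2C[C@@]3(C[C@H]12)C(=CO[Si](C)(C)C)CC=C[C@@H]3C
F4 | step 14 | cis-diol enal (3′-OH and 4′-OH both trans to the C5′ methyl) | C1C(=O)O[C@@H]2C[C@@]3(C[C@H]12)C(C=O)=C[C@@H](O)[C@@H](O)[C@@H]3C
F5 | step 14 | 3′-(4-nitrobenzoate) of 24 | C1C(=O)O[C@@H]2C[C@@]3(C[C@H]12)C(C=O)=C[C@H](OC(=O)c4ccc(cc4)[N+](=O)[O-])[C@@H](O)[C@@H]3C
F6 | step 20 | allylic bromide: 29 with CH2Br in place of CH2OH | C=C1C(=O)O[C@@H]2C[C@@]3(C[C@H]12)C(CBr)=C[C@H](O[Si](CC)(CC)CC)[C@@H](O[Si](CC)(CC)CC)[C@@H]3C
A1 | alternative 1 | 1-vinylcyclohexene with two silyloxy groups, a ring methyl and a quaternary carbon bearing CH2CH2OSi and CH2O(4-methoxybenzyl) arms | C=CC1=C[C@H](O[Si](C)(C)C(C)(C)C)[C@@H](O[Si](C)(C)C(C)(C)C)[C@H](C)[C@]1(CCO[Si](C)(C)C(C)(C)C)COCc2ccc(OC)cc2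
A2 | alternative 2 | alantolactone | C[C@H]1CCC[C@]2(C1=C[C@H]3[C@@H](C2)OC(=O)C3=C)C
A3 | alternative 2 | spiro methylene lactone without the three ring oxygens (vinyl methyl on C1′) | C=C1C(=O)O[C@@H]2C[C@@]3(C[C@H]12)C(C)=CCC[C@@H]3C
A4 | alternative 3 | 3′,4′-bis(tert-butyldimethylsilyl) ether of 33 | C=C1C(=O)O[C@@H]2C[C@@]3(C[C@H]12)C(COC(=O)/C(C)=C\C)=C[C@H](O[Si](C)(C)C(C)(C)C)[C@@H](O[Si](C)(C)C(C)(C)C)[C@@H]3C
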